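The numbers in the tables come from a simulation on assumed constants, and the scatter is random.

We begin from a leftover, the charge minus the product, and follow its logarithm in each run.

| flask | substrate | free catalyst | time |
|---|---|---|---|
| spring | 0.800 M | 0.0240 M |  |
| winter | 0.800 M | 0.0480 M |  |
| noon | 1.20 M | 0.0240 M |  |
| autumn | 2.00 M | 0.0240 M | 80 min |

- apparent order in [substrate] of the starting rate, round the charge of the spring run (the rate where two percent of its substrate have turned into product) (one fixed amount of product, the same in the runs compared)
- apparent order in [free catalyst] of the starting rate, round the charge of the spring run (the rate where two percent of its substrate have turned into product)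
- product in the autumn run at 80 min, as a share of the substrate charged

- Overall: substrate -> product, with free catalyst as catalyst.
- Constant volume, constant temperature.
- What is held in complexes is read along with the free species.
- An order is taken over about fifteen percent of the charge, up and down.

| run | time / min | [product] / M |
|---|---|---|
| spring run | 13 | 0.171 |
| spring run | 27 | 0.306 |
| spring run | 40 | 0.394 |
| spring run | 53 | 0.472 |
| spring run | 67 | 0.523 |
| spring run | 80 | 0.563 |
| winter run | 13 | 0.282 |
| winter run | 27 | 0.474 |
| winter run | 40 | 0.564 |
| winter run | 53 | 0.626 |
| winter run | 67 | 0.667 |
| winter run | 80 | 0.696 |
| noon run | 13 | 0.243 |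
| noon run | 27 | 0.449 |
| noon run | 40 | 0.592 |
| noon run | 53 | 0.700 |
| noon run | 67 | 0.791 |
| noon run | 80 | 0.861 |

(each reading ± 0.004 M)

From these columns we take the mean constant, the natural logarithm of charge over leftover divided by the time, a pseudo-first-order constant that replaces a whole curve by one number. From the last reading of each run, at 80 min, the spring run gives 0.0152 min⁻¹, the noon run 0.0158 min⁻¹ and the winter run 0.0255 min⁻¹. The first reading, at 13 min, shows the error of the replacement, since the spring run there stands higher, at 0.0185 min⁻¹, so the mean holds for the time at which it was taken. The autumn run is asked at that same 80 min, with the catalyst of spring and noon, so we carry their average, the mean constant at 0.0240 M of catalyst 0.0155 min⁻¹, and reckon 71.1 % of the charge as product; spring's constant alone gives 70.4 % and noon's 71.7 %, which is our margin. The first readings also give us rough orders, 0.850 in [substrate] and 0.854 in [free catalyst], both means over 13 min and not starting rates.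

The forecast gives orders of 0.94 in [substrate] and 0.93 in [free catalyst], and for the autumn run 70 %, lower than our yield, noting: “At 2 M, mild saturation could lower that somewhat”.

The autumn run gives 70.4 %, and the orders round the charge of the spring run are 0.96 in [substrate] and 0.97 in [free catalyst].

    free catalyst + substrate ⇌ catalyst-substrate complex, settled at all times (7.310 M⁻¹)
    catalyst-substrate complex + substrate ⇌ doubly bound catalyst, settled at all times (0.3990 M⁻¹)
    doubly bound catalyst → product + catalyst-substrate complex (2.952 min⁻¹)
    catalyst-substrate complex → spent catalyst + substrate (0.005622 min⁻¹)

The autumn run's mean constant is 0.0152 min⁻¹, beside the spring run's 0.0152 min⁻¹, and its yield lies 0.70 percentage points below our reckoning. In the winter run the rate near the start stands 1.9 times the spring run's at equal product. Twice the carried 0.0155 min⁻¹ gives 91.6 % for the winter run at 80 min, and its reading is 87.0 %.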